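## Structural features

The target is a 9,13;15,16-diepoxylabd-14-ene: a decalin (rings A and B) in which C9 is the spiro atom of a tetrahydrofuran (ring C, oxygen bridging C9 and C13) and C13 is in turn the spiro atom of a 2,3-dihydrofuran (ring D, enol ether C14=C15, methylene C16). The A/B fusion is cis, with H5 and the C10 methyl both on the β face; O9 is α with C11 β, the C8 acetate is α with its methyl β, and the C7 hydroxyl is β. Ring B carries oxygen on four neighbouring carbons (C6 ketone, C7 alcohol, C8 tertiary acetate, C9 ether). C5, C7, C8, C9 and C10 are stereocentres, three of them (C8, C9, C10) contiguous and fully substituted, and C13 is a sixth, remote one. Three features are fragile: the allylic spiro enol ether ionises at C13 with acid and then aromatises to a furan, the tertiary acetate sits next to a free hydroxyl and β to the ketone (acyl shift, elimination), and H5 is α to the ketone (loss of the cis fusion). The real difficulty is the C8/C9/C10 block: carbon has to be added to a C9 carbonyl between two quaternary carbons, with oxygen on the α face of both C8 and C9, and the C6 and C7 oxygens have to be unveiled in the right order. The key step uses the C6–C9 oxygen array next to the cis C5/C10 fusion: C8 and C9 are the two oxygenated carbons of a masked o-benzoquinone, C10 is its methylated diene terminus, and the C5–C6 bond of ring B is formed when a vinyl group on C8 of the derived bicyclo[2.2.2]octenol migrates by a [3,3] shift.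

## Logic of the disconnections

**42 ⇐ 41 ⇐ 40 ⇐ 39.** No skeletal bond is cut. The O7–H bond (from O7–Si), the C6 carbonyl (from C6–OH) and the O6–H bond (from O6–Si) are traced back in that order. The C6 carbonyl makes H5 epimerisable and the C8 acetate a β-leaving group, and a free O7–H beside the acetate invites acyl transfer, so both are allowed to exist only in 41 and 42. The gain is that all earlier compounds carry C6 and C7 as two differently silylated carbinols. The demand is two successive buffered desilylations, free of acid that ionises C13–O9 and free of alkoxide.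

**39 ⇐ 37.** The acetyl C–O8 bond and one C17–H bond are cut, which turns the tertiary acetate and its methyl into a C8 spiro-epoxide. Hydride at the methylene carbon gives the methyl group and an alkoxide that is acetylated while it is the only free oxygen. The gain is that the hindered tertiary ester is made in the reduction flask. The demand is attack at the epoxide methylene only, with ring D already an enol ether, since an alkyl iodide would not survive hydride.

**37 ⇐ 36 ⇐ 35.** The C14=C15 π bond is traced to a C14–I bond, and the O9–C13 bond of ring C is cut. O9 lies between two quaternary carbons and can only be alkylated intramolecularly by a cation-like tertiary carbon; an iodonium ion on a 2,5-dihydrofuran alkene provides that and leaves the leaving group at C14. The gain is that rings C and D and the C13 centre reduce to one trisubstituted alkene. The demand is 5-exo attack with the C14 arm turned toward C8, then elimination toward C15.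

**35 ⇐ 34.** The C8–O bond is cut to the exocyclic C8=C17 alkene. A carbon nucleophile is expected to enter a C8 carbonyl from the α face and give the wrong epimer, so carbon is placed on C8 first and oxygen is delivered second, from the 9α-hydroxyl. The gain is that the C8 configuration follows from C9. The demand is selection of the allylic alkene over the side-chain ring alkene.

**34 ⇐ 26 + 31.** The C9–C11 bond is cut. It is the one bond joining the bicyclic core to all six side-chain carbons, and the C9 carbonyl of 26 cannot enolise. The gain is convergence. The demand is carbonyl addition rather than conjugate addition, from the β face.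

**31 ⇐ 30 ⇐ 28 ⇐ 27.** The C–I and C–O bonds are exchanged, then the ring alkene and the vinyl C–C bond are cut by an enyne-metathesis retron. The gain is a three-step fragment from a single commercial ether. The demand is hydroboration at the vinyl group of 28 only.

**26 ⇐ 25 ⇐ 24.** The C9 carbonyl is traced to its dimethyl ketal, and C8=C17 is cut to the C8 carbonyl. The ketal keeps C9 silent until C8 has been converted. The demand is a non-basic olefination, because C7–H is acidic and O6 is a β-leaving group.

**24 ⇐ 23 ⇐ 22 ⇐ 20 ⇐ 19 ⇐ 17.** Cut in turn are O6–Si, C6–O (back to C6–Si), the second C4–CH3 bond, O7–Si and C7–O. Silicon is the latent C6 hydroxyl. It is exchanged for oxygen directly after the ring-A alkene is consumed, because its unmasking needs electrophilic bromine and peracid, which no later alkene or enol ether would tolerate. The C7 oxygen comes from the only enolate the C8 ketone can form. The demands are retention at C6 and attack anti to silicon at C7.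

**17 ⇐ 14.** The C5–C6 bond is cut and the C3–C8 bond is re-formed. The gain is that ring B, the cis fusion and C6 collapse into a bicyclo[2.2.2]octenol with one carbinol centre. The demands are a vinyl group syn to the alkene bridge and an E-vinylsilane.

**14 ⇐ 13 ⇐ 12 ⇐ 10 + 3, and 3 ⇐ 1.** These are the resolution, C–H traced to C–S, and the carbinol–vinyl bond (C8–C7). The sulfonyl group is kept until the α,α-dimethoxy ketone has been consumed, so that the ketone never meets a dissolving metal. The demand is addition to the carbonyl face on the side of the alkene bridge.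

**10 ⇐ 7 + 8 through 9, and 7 ⇐ 4.** The two cage bonds (C1–C10 and C2–C3 in target numbering) are cut by a Diels–Alder retron; the two alkene carbons of 8 become C1 and C2. The phenol oxygen of 7 is traced to an ortho C–H of 4. The demand is that 9 be trapped as it forms.

## Other disconnections considered

Alternative 1: The cut is C8–C9 of ring B. The forward step is a reductive cyclisation of the ynone–ketone A2 with samarium diiodide (divalent samarium), in which the β-carbon of the ynone (C8) is joined to the ketone carbon C9 to give the hydroxy enone A1.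
- In its favour: the C8 methyl, the C6 carbonyl, the C9 oxygen and all side-chain carbons arrive in one convergent ring closure. The C9–C bond is made intramolecularly, so no external nucleophile has to reach a ketone between two quaternary carbons. On these two points it is better than the chosen plan.
- Against it: the cis relation of C5 and C10 must already exist in A2, where C5 is α to the ynone carbonyl and can epimerise; the chosen cage enforces the cis fusion mechanically.
- Against it: the C9 configuration comes from a flexible transition state.
- Against it: A1 still needs trans-dioxygenation of the C7=C8 enone, with the C6 ketone (and so the labile H5) present throughout.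
- Against it: the side chain of A1 is a furan, one oxidation level above ring D. Reaching the spiro 2,3-dihydrofuran would need a net reduction at C16 together with C13–O bond formation against the aromatic stabilisation.
- Comparison: on carbon-skeleton step economy alternative 1 is equal or better; on ring D, on C7/C8 and on the security of C5 the chosen plan is stronger.

Alternative 2: The cut is C12=C13 of a ring-C enol ether. A titanium ethylidene generated in the flask (TiCl4, Zn, PbCl2, TMEDA, CH3CHBr2) first undergoes metathesis with the allyl group of the benzyloxyacetate A4, and the resulting titanium alkylidene then attacks the ester carbonyl, which closes ring C as the cyclic enol ether A3.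
- In its favour: the oxygen at C9 is tied into ring C by acylation and carbonyl–alkene metathesis, not by an addition at a buried tertiary oxygen. A4 needs only an allyl nucleophile at C9, the most dependable reagent for a hindered ketone. On that point it is better than the organocerium addition of the chosen plan.
- Against it: making A4 requires esterification of a tertiary C9 hydroxyl between two quaternary carbons, and the titanium reagent is used in large excess.
- Against it: A3 still lacks C14 and C15 and the spiro centre, so C13 must later be made quaternary with stereocontrol and ring D closed and unsaturated, all on an acid-labile enol ether. The chosen plan sets C13 and both rings in two steps from 35.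
- Comparison: alternative 2 says nothing about the cis-decalin or the C7/C8 oxygens, so it complements the chosen key step rather than competing with it. It is equal on mechanism-level reliability and weaker on step economy for rings C and D.

Alternative 3: The cuts are C1–C10 and C4–C5. The quinone A6 and the silyloxy diene A7 combine in an endo [4+2] cycloaddition to the cis-fused adduct A5.
- In its favour: one step from two cheap compounds gives the cis fusion, the C10 quaternary centre, the C8 methyl and both the C6 and C9 carbonyls. Catalytic enantioselective quinone cycloadditions are known, so no resolution would be needed. On front-end step count and on absolute stereocontrol it is better than the chosen plan.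
- Against it: ring A of A5 carries oxygen at C1 and C3 and no carbon substituent at C4, so two deoxygenations and a geminal dimethylation next to the ring fusion are required.
- Against it: the two carbonyls must be differentiated, C7 has no oxygen, and the cis ene-dione epimerises at C5 easily, with the C6 carbonyl present from the first step.
- Against it: the additions at C8 and C9 remain exactly as hard as in the chosen plan.
- Comparison: both plans rest on a [4+2] step. The chosen plan adds a [3,3] shift that leaves C7 ready for oxygenation, places oxygen at C8 and C9, and keeps C6 masked as silicon; alternative 3 is shorter at the front and longer and less secure at the back.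

Key step: step 7

Assumption: racemic 10, 12 and 13 are drawn as the enantiomer carried on after step 6, any regio- or stereoisomer of 10 with respect to the sulfonyl group converges in step 5, and the absolute configuration of 14 is to be secured by anomalous-dispersion X-ray analysis before material is advanced.

## Route

Step 1
Reactants: 1 ethynyl(dimethyl)phenylsilane
Product: 3 (E)-(2-iodovinyl)dimethylphenylsilane, via alkenylzirconocene chloride 2 (not isolated)
Conditions: Cp2Zr(H)Cl, THF, rt; then I2, 0 °C
Reagents that add atoms: iodine, II
Why: Syn-hydrozirconation of the terminal silylalkyne puts zirconium on the unsubstituted carbon; iodinolysis of the C–Zr bond proceeds with retention, so the E geometry that later fixes C6 is set here.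

Step 2
Reactants: 4 2,4-dimethylanisole
Product: 7 2-methoxy-3,5-dimethylphenol, via aryllithium 5 (not isolated), via aryl dimethyl boronate 6 (not isolated)
Conditions: n-BuLi, TMEDA, Et2O, 0 °C → rt; B(OMe)3, −78 °C; then AcOH, H2O2, 0 °C
Reagents that add atoms: hydrogen peroxide, OO
Why: Directed ortho-metalation at the only free position beside the methoxy group (ring lithiation is preferred over lateral lithiation with n-BuLi·TMEDA), borylation and oxidative C–B to C–O exchange in one flask.

Step 3
Reactants: 7 2-methoxy-3,5-dimethylphenol; 8 phenyl vinyl sulfone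
Product: 10 rac-3,3-dimethoxy-4,6-dimethyl-7-(phenylsulfonyl)bicyclo[2.2.2]oct-5-en-2-one (sulfonyl syn to C5=C6), via masked o-benzoquinone 9 (not isolated)
Conditions: PhI(OAc)2, MeOH, 8 (5 equiv), slow addition of 7, 0 °C → 50 °C
Reagents that add atoms: methanol, CO
Why: Hypervalent-iodine oxidative dearomatisation in methanol gives the 6,6-dimethoxycyclohexa-2,4-dienone, which the electron-poor alkene intercepts in a Diels–Alder reaction before it can dimerise. The sulfonyl group turns ethylene into a competent dienophile and is removed in step 5, so the orientation at the sulfonyl carbon is immaterial.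

Step 4
Reactants: 3 (E)-(2-iodovinyl)dimethylphenylsilane; 10 rac-sulfonyl ketone
Product: 12 rac-2-[(E)-2-(dimethylphenylsilyl)vinyl]-3,3-dimethoxy-4,6-dimethyl-7-(phenylsulfonyl)bicyclo[2.2.2]oct-5-en-2-ol (vinyl syn to C5=C6), via silylvinyllithium 11 (not isolated)
Conditions: 3, t-BuLi (2 equiv per 3), Et2O, −78 °C; then 10 (0.45 equiv), THF, −78 → −40 °C; H2O
Reagents that add atoms: none
Why: Iodine–lithium exchange with retention of alkene geometry, then 1,2-addition to the ketone from the face flanked by the sp2 bridge, not past the ethano-bridge hydrogens, which places the vinyl group syn to the alkene as the [3,3] shift requires. The excess reagent covers any deprotonation next to the sulfone.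

Step 5
Reactants: 12 rac-sulfonyl carbinol
Product: 13 rac-2-[(E)-2-(dimethylphenylsilyl)vinyl]-3,3-dimethoxy-4,6-dimethylbicyclo[2.2.2]oct-5-en-2-ol
Conditions: Na(Hg) (6%), Na2HPO4, MeOH/THF, −20 °C → rt
Reagents that add atoms: none
Why: Reductive desulfonylation by electron transfer. It is placed after the carbonyl addition so that the α,α-dimethoxy ketone is never exposed to a dissolving metal; the alkene, vinylsilane and ketal are inert.

Step 6
Reactants: 13 rac-carbinol
Product: 14 2-[(E)-2-(dimethylphenylsilyl)vinyl]-3,3-dimethoxy-4,6-dimethylbicyclo[2.2.2]oct-5-en-2-ol (single enantiomer; vinyl syn to C5=C6)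
Conditions: preparative SFC, amylose tris(3,5-dimethylphenylcarbamate) phase, CO2/i-PrOH
Reagents that add atoms: none
Why: Chromatographic resolution on a chiral stationary phase; no stereocentre is made. It fixes the absolute configuration of C10 for the rest of the route.

Step 7
Reactants: 14 enantiopure vinyl carbinol
Product: 17 cis-fused 6α-(dimethylphenylsilyl)-9,9-dimethoxy-4,10-dimethyloctal-3-en-8-one (target numbering; H5 and the C10 methyl β), via potassium alkoxide 15 (not isolated), via potassium enolate 16 (not isolated)
Conditions: KH, 18-crown-6, THF, 0 °C → rt; AcOH, −78 °C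
Reagents that add atoms: none
Why: KH with 18-crown-6 gives the dissociated alkoxide 15; a charge-accelerated [3,3] sigmatropic shift (anionic oxy-Cope rearrangement) then joins the silylated vinyl terminus (future C6) to the unsubstituted cage alkene carbon (future C5) while the carbinol–bridgehead bond (future C8–C3) breaks, and the enolate 16 is protonated to 17. The nearest established reaction class is the alkoxide-accelerated oxy-Cope shift of vinyl carbinols built on bicyclo[2.2.2]octenones that come from masked o-benzoquinone cycloadditions, a route to cis-fused decalins. Ring B is closed by the sigmatropic shift itself, a suprafacial six-electron process through a boat-shaped six-membered array enforced by the cage, so the six-membered ring forms as the bicycle opens and ring A is what is left of the cage. C5 is controlled by the cage: the vinyl group reaches only the alkene face turned toward the carbinol bridge, and with C10 the methylated bridgehead on that side, H5 ends cis to the C10 methyl. C6 is controlled by the E geometry of the vinylsilane in the boat, which keeps silicon on the outside of the cage and so trans to H5 (6α). The step needs the [3,3] path to win over fragmentation of the alkoxide and over attack of oxygen on silicon; the syn arrangement set in step 4, the strain released on opening the cage and a silyl group with no leaving group on silicon secure this. The shift delivers the enolate across C7–C8 only, the same regiochemistry that the deprotonation in step 8 reproduces.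

Step 8
Reactants: 17 silyl ketone
Product: 19 cis-fused 7β-hydroxy-6α-(dimethylphenylsilyl)-9,9-dimethoxy-4,10-dimethyloctal-3-en-8-one, via sodium enolate 18 (not isolated)
Conditions: NaN(SiMe3)2, THF, −78 °C; 2-(phenylsulfonyl)-3-phenyloxaziridine, −78 °C; AcOH
Reagents that add atoms: 2-(phenylsulfonyl)-3-phenyloxaziridine, O=S(=O)(c1ccccc1)N1OC1c1ccccc1
Why: Only C7 can be deprotonated (C9 is a fully substituted ketal carbon), so NaN(SiMe3)2 gives the sodium enolate 18 across C7–C8, a counter-ion that suits this oxidant and disfavours addition to the sulfonimine by-product. Enolate hydroxylation by the N-sulfonyloxaziridine should occur anti to the α-silyl group on C6, which is also the convex face, giving the 7β-alcohol.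

Step 9
Reactants: 19 hydroxy ketone
Product: 20 cis-fused 7β-(tert-butyldimethylsilyloxy)-6α-(dimethylphenylsilyl)-9,9-dimethoxy-4,10-dimethyloctal-3-en-8-one
Conditions: TBSOTf, 2,6-lutidine, CH2Cl2, −78 → 0 °C
Reagents that add atoms: tert-butyldimethylsilyl triflate, CC(C)(C)[Si](C)(C)OS(=O)(=O)C(F)(F)F
Why: Silylation of the secondary alcohol with a silyl triflate. The robust silyl ether is chosen because O7 stays masked until the last step.

Step 10
Reactants: 20 silyl ether
Product: 22 cis-fused 7β-(tert-butyldimethylsilyloxy)-6α-(dimethylphenylsilyl)-9,9-dimethoxy-4,4,10-trimethyldecalin-8-one, via sulfonyl hydrazide 21 (not isolated)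
Conditions: Fe(acac)3 (cat.), PhSiH3, CH2=NNHSO2(n-C8H17), THF/MeOH, rt; then MeOH, 60 °C
Reagents that add atoms: formaldehyde octane-1-sulfonylhydrazone, C=NNS(=O)(=O)CCCCCCCC
Why: Metal-hydride hydrogen-atom transfer to C3 gives the tertiary C4 radical, which adds to the hydrazone carbon; warming in methanol expels sulfinate and dinitrogen to leave the methyl group (Markovnikov hydromethylation of an unactivated alkene). C4 becomes a non-stereogenic gem-dimethyl carbon, and the ketone, silyl ether and arylsilane are spectators.

Step 11
Reactants: 22 gem-dimethyl silane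
Product: 23 cis-fused 6α-hydroxy-7β-(tert-butyldimethylsilyloxy)-9,9-dimethoxy-4,4,10-trimethyldecalin-8-one
Conditions: KBr, AcOOH, NaOAc, AcOH, 0 °C → rt
Reagents that add atoms: peracetic acid, CC(=O)OO
Why: Fleming–Tamao oxidation: ipso-bromodesilylation of the phenyl group, peroxide attack at silicon and 1,2-shift of C6 from silicon to oxygen with retention give the 6α-alcohol. It is done here because from step 13 on the molecule always holds an alkene or enol ether that would not survive these reagents; the ketal beside the carbonyl resists the buffered acid.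

Step 12
Reactants: 23 C6 alcohol
Product: 24 cis-fused 6α-(triethylsilyloxy)-7β-(tert-butyldimethylsilyloxy)-9,9-dimethoxy-4,4,10-trimethyldecalin-8-one
Conditions: TESOTf, 2,6-lutidine, CH2Cl2, −78 → 0 °C
Reagents that add atoms: triethylsilyl triflate, CC[Si](CC)(CC)OS(=O)(=O)C(F)(F)F
Why: Silylation; the more labile triethylsilyl group is used because O6 must be freed before O7 at the end.

Step 13
Reactants: 24 bis-silyl ketone
Product: 25 cis-fused 6α-(triethylsilyloxy)-7β-(tert-butyldimethylsilyloxy)-9,9-dimethoxy-4,4,10-trimethyl-8-methylenedecalin
Conditions: Cp2TiMe2, toluene, 70 °C, dark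
Reagents that add atoms: dimethyltitanocene, [CH3-].[CH3-].[Ti+4].c1cc[cH-]c1.c1cc[cH-]c1
Why: Carbonyl methylenation by the titanium methylidene formed thermally from Cp2TiMe2. It is non-basic, so C7 is not epimerised and the O6 group is not eliminated. Carbon is placed on C8 before oxygen because a methyl nucleophile is expected to enter this carbonyl from the α face (the β face lies under the axial C10 methyl) and give the wrong epimer.

Step 14
Reactants: 25 methylene ketal
Product: 26 cis-fused 6α-(triethylsilyloxy)-7β-(tert-butyldimethylsilyloxy)-4,4,10-trimethyl-8-methylenedecalin-9-one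
Conditions: PPTS (cat.), acetone/H2O, rt
Reagents that add atoms: water, O
Why: Acid-catalysed ketal hydrolysis; the allylic oxocarbenium ion forms easily, so conditions mild enough for both silyl ethers suffice.

Step 15
Reactants: 27 allyl propargyl ether
Product: 28 3-vinyl-2,5-dihydrofuran
Conditions: first-generation Grubbs catalyst RuCl2(PCy3)2(=CHPh) (cat.), ethylene (1 atm), CH2Cl2, rt
Reagents that add atoms: none
Why: Ring-closing enyne metathesis in the exo mode gives the five-membered ring and the vinyl group with no loss of atoms.

Step 16
Reactants: 28 3-vinyl-2,5-dihydrofuran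
Product: 30 2-(2,5-dihydrofuran-3-yl)ethanol, via B-alkyl-9-BBN 29 (not isolated)
Conditions: 9-BBN, THF, 0 °C → rt; then NaOH, H2O2, 0 °C
Reagents that add atoms: hydrogen peroxide, OO
Why: Hydroboration–oxidation; the bulky borane selects the monosubstituted vinyl group over the trisubstituted ring alkene and places boron on the terminal carbon.

Step 17
Reactants: 30 2-(2,5-dihydrofuran-3-yl)ethanol
Product: 31 3-(2-iodoethyl)-2,5-dihydrofuran
Conditions: I2, PPh3, imidazole, CH2Cl2, 0 °C
Reagents that add atoms: iodine, II
Why: Appel-type conversion of a primary alcohol into the iodide through the alkoxyphosphonium salt.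

Step 18
Reactants: 31 3-(2-iodoethyl)-2,5-dihydrofuran; 26 methylene ketone
Product: 34 cis-fused 9α-hydroxy-9β-[2-(2,5-dihydrofuran-3-yl)ethyl]-6α-(triethylsilyloxy)-7β-(tert-butyldimethylsilyloxy)-4,4,10-trimethyl-8-methylenedecalin, via alkyllithium 32 (not isolated), via alkylcerium dichloride 33 (not isolated)
Conditions: 31, t-BuLi (2 equiv per 31), Et2O/pentane, −78 °C; CeCl3, THF, −78 °C; then 26, −78 → −40 °C; aq. NH4Cl
Reagents that add atoms: none
Why: Iodine–lithium exchange, transmetalation and organocerium 1,2-addition to the non-enolisable ketone; organocerium reagents favour carbonyl over conjugate addition and tolerate hindrance. Ring B is expected to adopt the chair that keeps O6 and O7 equatorial and avoids the syn-diaxial clash of the C4 and C10 methyl groups; in that chair the α face of C9 lies under the axial C4 carbon, so the reagent should enter from the convex β face and give 9α-OH with C11 β.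

Step 19
Reactants: 34 allylic alcohol
Product: 35 cis-fused 8α,17-epoxy-9α-hydroxy-9β-[2-(2,5-dihydrofuran-3-yl)ethyl]-6α-(triethylsilyloxy)-7β-(tert-butyldimethylsilyloxy)-4,4,10-trimethyldecalin
Conditions: VO(acac)2 (cat.), t-BuOOH, CH2Cl2, 0 °C → rt
Reagents that add atoms: tert-butyl hydroperoxide, CC(C)(C)OO
Why: Hydroxyl-directed epoxidation: the vanadate ester of the 9α-hydroxyl delivers oxygen to the α face of the adjacent exocyclic alkene, so O8 is set cis to O9. Allylic alkenes react much faster than the bishomoallylic ring alkene of the side chain.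

Step 20
Reactants: 35 epoxy alcohol
Product: 36 iodo spiro ether: 8α,17-epoxy-9α,13-epoxy-14-iodo-15,16-epoxy skeleton with 6α-(triethylsilyloxy) and 7β-(tert-butyldimethylsilyloxy) groups (iodine trans to O9 on ring D; C16 on the side of C10)
Conditions: NIS, CH2Cl2, −20 → 0 °C, dark
Reagents that add atoms: N-iodosuccinimide, O=C1CCC(=O)N1I
Why: Iodoetherification: iodonium formation on the trisubstituted alkene, 5-exo-trig Markovnikov attack of the tertiary hydroxyl at C13, anti addition. The iodine-bearing C14 arm is expected to turn toward the flatter C8 spiro-epoxide side and the C16 methylene toward the quaternary C10, which is the C13 configuration of 42.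

Step 21
Reactants: 36 iodo spiro ether
Product: 37 spiro enol ether: 8α,17-epoxy-9α,13;15,16-diepoxy-14-ene skeleton with 6α-(triethylsilyloxy) and 7β-(tert-butyldimethylsilyloxy) groups
Conditions: DBU, toluene, 100 °C
Reagents that add atoms: none
Why: E2 dehydroiodination. C13 is quaternary and the iodide is neopentyl-like, so substitution is shut off and only C15 offers an anti hydrogen, which gives the C14=C15 enol ether.

Step 22
Reactants: 37 epoxy enol ether
Product: 39 8α-acetoxy-6α-(triethylsilyloxy)-7β-(tert-butyldimethylsilyloxy)-9α,13;15,16-diepoxy-5β-labd-14-ene, via lithium alkoxide 38 (not isolated)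
Conditions: LiEt3BH, THF, 0 °C → rt; then Ac2O, DMAP (cat.), 0 °C → rt
Reagents that add atoms: acetic anhydride, CC(=O)OC(C)=O
Why: SN2 opening of the 1,1-disubstituted epoxide by hydride at the methylene carbon gives the C8 methyl group and the tertiary alkoxide with oxygen left on the α face. Acylation of that alkoxide in the same flask installs the tertiary acetate while no other oxygen is free.

Step 23
Reactants: 39 bis-silyl acetate
Product: 40 8α-acetoxy-6α-hydroxy-7β-(tert-butyldimethylsilyloxy)-9α,13;15,16-diepoxy-5β-labd-14-ene
Conditions: HF·pyridine, pyridine (excess), THF, 0 °C; aq. NaHCO3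
Reagents that add atoms: none
Why: Selective desilylation: triethylsilyl ethers are cleaved far faster than tert-butyldimethylsilyl ethers, and the O7 ether is further shielded by the quaternary C8. Excess pyridine keeps the medium too weakly acidic to ionise the spiro enol ether.

Step 24
Reactants: 40 C6 alcohol
Product: 41 8α-acetoxy-7β-(tert-butyldimethylsilyloxy)-9α,13;15,16-diepoxy-5β-labd-14-en-6-one
Conditions: Dess–Martin periodinane, pyridine, CH2Cl2, 0 °C → rt
Reagents that add atoms: none
Why: Dess–Martin oxidation of the secondary alcohol under buffered, neutral conditions, so the cis fusion at C5 and the β-acetoxy ketone are not disturbed.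

Step 25
Reactants: 41 silyloxy ketone
Product: 42 8α-acetoxy-7β-hydroxy-9α,13;15,16-diepoxy-5β-labd-14-en-6-one (CNP0275274.1)
Conditions: TBAF, AcOH (1:1), THF, 0 °C → rt; pH 7 buffer
Reagents that add atoms: none
Why: Fluoride-mediated cleavage of the α-silyloxy ketone. Acetic acid protonates the alkoxide as it forms, so acetyl migration from O8 to O7, β-elimination of acetate and epimerisation at C5 should not start.

## Compound list

1 | ethynyl(dimethyl)phenylsilane | C#C[Si](C)(C)c1ccccc1 | starting material
2 | (E)-[2-(dimethylphenylsilyl)vinyl]zirconocene chloride (not isolated) | C[Si](C)(/C=C/[Zr](Cl)(C1C=CC=C1)C1C=CC=C1)c1ccccc1 | intermediate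
3 | (E)-(2-iodovinyl)dimethylphenylsilane | I/C=C/[Si](C)(C)c1ccccc1 | intermediate
4 | 2,4-dimethylanisole | COc1ccc(C)cc1C | starting material
5 | 2-methoxy-3,5-dimethylphenyllithium (not isolated) | [Li]c1cc(C)cc(C)c1OC | intermediate
6 | dimethyl (2-methoxy-3,5-dimethylphenyl)boronate (not isolated) | COB(OC)c1cc(C)cc(C)c1OC | intermediate
7 | 2-methoxy-3,5-dimethylphenol | COc1c(O)cc(C)cc1C | intermediate
8 | phenyl vinyl sulfone | C=CS(=O)(=O)c1ccccc1 | starting material
9 | 6,6-dimethoxy-3,5-dimethylcyclohexa-2,4-dien-1-one (not isolated) | O=C1C=C(C)C=C(C)C1(OC)OC | intermediate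
10 | rac-3,3-dimethoxy-4,6-dimethyl-7-(phenylsulfonyl)bicyclo[2.2.2]oct-5-en-2-one, sulfonyl syn to C5=C6 (racemate; one enantiomer drawn) | O=C1[C@@H]2[C@@H](S(=O)(=O)c3ccccc3)C[C@@](C)(C=C2C)C1(OC)OC | intermediate
11 | (E)-[2-(dimethylphenylsilyl)vinyl]lithium (not isolated) | [Li]/C=C/[Si](C)(C)c1ccccc1 | intermediate
12 | rac-2-[(E)-2-(dimethylphenylsilyl)vinyl]-3,3-dimethoxy-4,6-dimethyl-7-(phenylsulfonyl)bicyclo[2.2.2]oct-5-en-2-ol, vinyl syn to C5=C6 (racemate; one enantiomer drawn) | O[C@]1(/C=C/[Si](C)(C)c2ccccc2)[C@@H]3[C@@H](S(=O)(=O)c4ccccc4)C[C@@](C)(C=C3C)C1(OC)OC | intermediate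
13 | rac-2-[(E)-2-(dimethylphenylsilyl)vinyl]-3,3-dimethoxy-4,6-dimethylbicyclo[2.2.2]oct-5-en-2-ol (racemate; one enantiomer drawn) | O[C@]1(/C=C/[Si](C)(C)c2ccccc2)[C@@H]3CC[C@@](C)(C=C3C)C1(OC)OC | intermediate
14 | 2-[(E)-2-(dimethylphenylsilyl)vinyl]-3,3-dimethoxy-4,6-dimethylbicyclo[2.2.2]oct-5-en-2-ol, single enantiomer, vinyl syn to C5=C6 | O[C@]1(/C=C/[Si](C)(C)c2ccccc2)[C@@H]3CC[C@@](C)(C=C3C)C1(OC)OC | intermediate
15 | potassium alkoxide of 14 (not isolated) | [K+].[O-][C@]1(/C=C/[Si](C)(C)c2ccccc2)[C@@H]3CC[C@@](C)(C=C3C)C1(OC)OC | intermediate
16 | potassium C7=C8 enolate of 17 (not isolated) | [K+].[O-]C1=C[C@H]([Si](C)(C)c2ccccc2)[C@@H]3C(C)=CCC[C@]3(C)C1(OC)OC | intermediate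
17 | cis-fused 6α-(dimethylphenylsilyl)-9,9-dimethoxy-4,10-dimethyloctal-3-en-8-one (H5 β, 10-methyl β) | O=C1C[C@H]([Si](C)(C)c3ccccc3)[C@@H]2C(C)=CCC[C@]2(C)C1(OC)OC | intermediate
18 | sodium C7=C8 enolate of 17 (not isolated) | [Na+].[O-]C1=C[C@H]([Si](C)(C)c2ccccc2)[C@@H]3C(C)=CCC[C@]3(C)C1(OC)OC | intermediate
19 | 7β-hydroxy derivative of 17 | O=C1[C@@H](O)[C@H]([Si](C)(C)c3ccccc3)[C@@H]2C(C)=CCC[C@]2(C)C1(OC)OC | intermediate
20 | 7β-(tert-butyldimethylsilyloxy) derivative of 17 | O=C1[C@@H](O[Si](C)(C)C(C)(C)C)[C@H]([Si](C)(C)c3ccccc3)[C@@H]2C(C)=CCC[C@]2(C)C1(OC)OC | intermediate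
21 | N'-alkyl octane-1-sulfonohydrazide at the new C4 methylene (C4 epimers, not isolated) | O=C1[C@@H](O[Si](C)(C)C(C)(C)C)[C@H]([Si](C)(C)c3ccccc3)[C@@H]2C(C)(CNNS(=O)(=O)CCCCCCCC)CCC[C@]2(C)C1(OC)OC | intermediate
22 | cis-fused 7β-(tert-butyldimethylsilyloxy)-6α-(dimethylphenylsilyl)-9,9-dimethoxy-4,4,10-trimethyldecalin-8-one | O=C1[C@@H](O[Si](C)(C)C(C)(C)C)[C@H]([Si](C)(C)c3ccccc3)[C@@H]2C(C)(C)CCC[C@]2(C)C1(OC)OC | intermediate
23 | cis-fused 6α-hydroxy-7β-(tert-butyldimethylsilyloxy)-9,9-dimethoxy-4,4,10-trimethyldecalin-8-one | O=C1[C@@H](O[Si](C)(C)C(C)(C)C)[C@H](O)[C@@H]2C(C)(C)CCC[C@]2(C)C1(OC)OC | intermediate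
24 | cis-fused 6α-(triethylsilyloxy)-7β-(tert-butyldimethylsilyloxy)-9,9-dimethoxy-4,4,10-trimethyldecalin-8-one | O=C1[C@@H](O[Si](C)(C)C(C)(C)C)[C@H](O[Si](CC)(CC)CC)[C@@H]2C(C)(C)CCC[C@]2(C)C1(OC)OC | intermediate
25 | 8-methylene analogue of 24 (9,9-dimethoxy) | C=C1[C@@H](O[Si](C)(C)C(C)(C)C)[C@H](O[Si](CC)(CC)CC)[C@@H]2C(C)(C)CCC[C@]2(C)C1(OC)OC | intermediate
26 | cis-fused 6α-(triethylsilyloxy)-7β-(tert-butyldimethylsilyloxy)-4,4,10-trimethyl-8-methylenedecalin-9-one | C=C1[C@@H](O[Si](C)(C)C(C)(C)C)[C@H](O[Si](CC)(CC)CC)[C@@H]2C(C)(C)CCC[C@]2(C)C1=O | intermediate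
27 | allyl propargyl ether | C#CCOCC=C | starting material
28 | 3-vinyl-2,5-dihydrofuran | C=CC1=CCOC1 | intermediate
29 | B-[2-(2,5-dihydrofuran-3-yl)ethyl]-9-borabicyclo[3.3.1]nonane (not isolated) | C1CCC2CCCC1B2CCC1=CCOC1 | intermediate
30 | 2-(2,5-dihydrofuran-3-yl)ethanol | OCCC1=CCOC1 | intermediate
31 | 3-(2-iodoethyl)-2,5-dihydrofuran | ICCC1=CCOC1 | intermediate
32 | [2-(2,5-dihydrofuran-3-yl)ethyl]lithium (not isolated) | [Li]CCC1=CCOC1 | intermediate
33 | [2-(2,5-dihydrofuran-3-yl)ethyl]cerium dichloride (not isolated) | Cl[Ce](Cl)CCC1=CCOC1 | intermediate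
34 | 9α-hydroxy-9β-[2-(2,5-dihydrofuran-3-yl)ethyl] adduct of 26 | C=C1[C@@H](O[Si](C)(C)C(C)(C)C)[C@H](O[Si](CC)(CC)CC)[C@@H]2C(C)(C)CCC[C@]2(C)[C@@]1(O)CCC3=CCOC3 | intermediate
35 | 8α,17-epoxide of 34 (epoxide oxygen cis to the 9α-hydroxyl) | C1O[C@@]12[C@@H](O[Si](C)(C)C(C)(C)C)[C@H](O[Si](CC)(CC)CC)[C@@H]3C(C)(C)CCC[C@]3(C)[C@@]2(O)CCC4=CCOC4 | intermediate
36 | iodo spiro ether (9α,13-epoxy, 14-iodo trans to O9, 15,16-epoxy; 8α,17-epoxide retained) | C1O[C@@]12[C@@H](O[Si](C)(C)C(C)(C)C)[C@H](O[Si](CC)(CC)CC)[C@@H]3C(C)(C)CCC[C@]3(C)[C@@]24CC[C@@]5([C@H](I)COC5)O4 | intermediate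
37 | spiro enol ether (9α,13;15,16-diepoxy-14-ene; 8α,17-epoxide retained) | C1O[C@@]12[C@@H](O[Si](C)(C)C(C)(C)C)[C@H](O[Si](CC)(CC)CC)[C@@H]3C(C)(C)CCC[C@]3(C)[C@@]24CC[C@@]5(C=COC5)O4 | intermediate
38 | lithium 8α-alkoxide from hydride opening of 37 (not isolated) | [Li+].C[C@@]1([O-])[C@@H](O[Si](C)(C)C(C)(C)C)[C@H](O[Si](CC)(CC)CC)[C@@H]2C(C)(C)CCC[C@]2(C)[C@@]13CC[C@@]4(C=COC4)O3 | intermediate
39 | 8α-acetoxy-6α-(triethylsilyloxy)-7β-(tert-butyldimethylsilyloxy)-9α,13;15,16-diepoxy-5β-labd-14-ene | C[C@@]1(OC(C)=O)[C@@H](O[Si](C)(C)C(C)(C)C)[C@H](O[Si](CC)(CC)CC)[C@@H]2C(C)(C)CCC[C@]2(C)[C@@]13CC[C@@]4(C=COC4)O3 | intermediate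
40 | 8α-acetoxy-6α-hydroxy-7β-(tert-butyldimethylsilyloxy)-9α,13;15,16-diepoxy-5β-labd-14-ene | C[C@@]1(OC(C)=O)[C@@H](O[Si](C)(C)C(C)(C)C)[C@H](O)[C@@H]2C(C)(C)CCC[C@]2(C)[C@@]13CC[C@@]4(C=COC4)O3 | intermediate
41 | 8α-acetoxy-7β-(tert-butyldimethylsilyloxy)-9α,13;15,16-diepoxy-5β-labd-14-en-6-one | C[C@@]1(OC(C)=O)[C@@H](O[Si](C)(C)C(C)(C)C)C(=O)[C@@H]2C(C)(C)CCC[C@]2(C)[C@@]13CC[C@@]4(C=COC4)O3 | intermediate
42 | 8α-acetoxy-7β-hydroxy-9α,13;15,16-diepoxy-5β-labd-14-en-6-one (CNP0275274.1) | CC(=O)O[C@]1(C)[C@@H](O)C(=O)[C@@H]2C(C)(C)CCC[C@]2(C)[C@@]12CC[C@@]1(C=COC1)O2 | target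

## Step count and least certain steps

Total: 25 steps. Longest linear sequence: 21 steps (steps 2–14 and 18–25, from 4); step 1 and steps 15–17 are side branches.

**Step 7 (key step).** Bond formation at C5 takes place next to the quaternary C10 with a bulky silyl terminus. A slow [3,3] shift would let fragmentation of the strained alkoxide, or decomposition under prolonged exposure to KH, compete. Fallback, from 14 back to 17: the neutral siloxy variant of the same shift. 14 is silylated (N-trimethylsilylimidazole, neat, 60 °C) to its trimethylsilyl ether F1. F1 is heated in a sealed tube (toluene, about 200 °C) to the trimethylsilyl enol ether F2. Mild methanolysis (K2CO3, MeOH) then gives 17. No alkoxide is present at any time.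

**Step 13.** The carbonyl lies between a ketal carbon and a silyloxy methine, so the titanium methylidene may fail to engage it, and prolonged heating risks silyl loss. Fallback, from 24 back to 25: Peterson olefination. Me3SiCH2Li with CeCl3 adds to the carbonyl to give the β-hydroxysilane F3 (either C8 epimer serves). KN(SiMe3)2 in THF then induces syn-elimination to 25.

**Step 18.** The carbonyl is hindered and the methylene terminus is open, so conjugate addition can compete. Attack from the α face would follow if ring B populates the other chair. Fallback, from 26 back to 35 (step 19 is then not needed): the enone is first epoxidised nucleophilically (t-BuOOH, DBU) to the spiro-epoxy ketone F4, ring closure being expected on the α face, away from the axial C10 methyl. No conjugate acceptor remains. The organocerium reagent 33 then adds to the carbonyl anti to the polar C8–O bond (Felkin–Anh control), that is from the β face, and gives 35 directly.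

**Step 20.** Diastereoselection at C13 rests on a modest steric difference between the C8 and C10 sides, so attack on the wrong alkene face may compete. Fallback, from 35 directly to 37 with no new compound (F0): a Wacker-type oxidative cyclisation with divalent palladium (Pd(OCOCF3)2, a chiral pyridine–oxazoline ligand, O2, toluene). Oxypalladation at C13 is followed by β-hydride elimination toward C15, the only position with hydrogen. The ligand, not the substrate, then decides the face, and step 21 is not needed.

**Step 23.** Even buffered HF may ionise the allylic C13–O9 bond and start aromatisation of ring D. Fallback, from 37 back to 40: the triethylsilyl group is removed before the acetate exists, with a limited amount of TBAF (THF, −20 → 0 °C), which is harmless to the enol ether and much slower at the O7 silyl ether beside the quaternary C8, to give the C6 alcohol F5. LiEt3BH followed by Ac2O/DMAP then acetylates both O6 and O8 to the diacetate F6. K2CO3 in MeOH at 0 °C cleaves the secondary O6 acetate much faster than the hindered tertiary one and gives 40.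

## Further compounds

F1 | step 7 | trimethylsilyl ether of 14 | C[Si](C)(C)O[C@]1(/C=C/[Si](C)(C)c2ccccc2)[C@@H]3CC[C@@](C)(C=C3C)C1(OC)OC
F2 | step 7 | trimethylsilyl enol ether (C7=C8) of 17 | C[Si](C)(C)OC1=C[C@H]([Si](C)(C)c2ccccc2)[C@@H]3C(C)=CCC[C@]3(C)C1(OC)OC
F3 | step 13 | 8-hydroxy-8-(trimethylsilylmethyl) adduct of 24 (C8 configuration open) | C[Si](C)(C)CC1(O)[C@@H](O[Si](C)(C)C(C)(C)C)[C@H](O[Si](CC)(CC)CC)[C@@H]2C(C)(C)CCC[C@]2(C)C1(OC)OC
F4 | step 18 | 8α,17-epoxy-9-ketone from 26 | C1O[C@@]12[C@@H](O[Si](C)(C)C(C)(C)C)[C@H](O[Si](CC)(CC)CC)[C@@H]3C(C)(C)CCC[C@]3(C)C2=O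
F0 | step 20 | none | none
F5 | step 23 | 6α-hydroxy analogue of 37 | C1O[C@@]12[C@@H](O[Si](C)(C)C(C)(C)C)[C@H](O)[C@@H]3C(C)(C)CCC[C@]3(C)[C@@]24CC[C@@]5(C=COC5)O4
F6 | step 23 | 6α,8α-diacetoxy-7β-(tert-butyldimethylsilyloxy)-9α,13;15,16-diepoxy-5β-labd-14-ene | C[C@@]1(OC(C)=O)[C@@H](O[Si](C)(C)C(C)(C)C)[C@H](OC(C)=O)[C@@H]2C(C)(C)CCC[C@]2(C)[C@@]13CC[C@@]4(C=COC4)O3
A1 | alternative 1 | cis-fused 9α-hydroxy-9β-[2-(3-furyl)ethyl]-4,4,8,10-tetramethyloctal-7-en-6-one | CC1=CC(=O)[C@@H]2C(C)(C)CCC[C@]2(C)[C@@]1(O)CCc1ccoc1
A2 | alternative 1 | 1-[cis-2-(but-2-ynoyl)-1,3,3-trimethylcyclohexyl]-3-(furan-3-yl)propan-1-one | CC#CC(=O)[C@@H]1C(C)(C)CCC[C@]1(C)C(=O)CCc1ccoc1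
A3 | alternative 2 | spiro 2,3-dihydrofuran (ring C with C12=C13) carrying the benzyloxymethyl arm and the C6 dioxolane | CC1=CC2(OCCO2)[C@@H]3C(C)(C)CCC[C@]3(C)[C@@]14CC=C(COCc5ccccc5)O4
A4 | alternative 2 | 9β-allyl 9α-(benzyloxyacetate) of the C6-dioxolane octalin | CC1=CC2(OCCO2)[C@@H]3C(C)(C)CCC[C@]3(C)[C@]1(CC=C)OC(=O)COCc1ccccc1
A5 | alternative 3 | cis-fused 1-methoxy-3-(trimethylsilyloxy)-8,10-dimethyloctalin-6,9-dione cycloadduct | CC1=CC(=O)[C@@H]2CC(O[Si](C)(C)C)=C[C@H](OC)[C@]2(C)C1=O
A6 | alternative 3 | 2,6-dimethyl-1,4-benzoquinone | CC1=CC(=O)C=C(C)C1=O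
A7 | alternative 3 | (E)-1-methoxy-3-(trimethylsilyloxy)buta-1,3-diene | CO/C=C/C(=C)O[Si](C)(C)C
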